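**Retrosynthetic overview**
- The target is the (S)-5-acetate of [10]-gingerol; the last disconnection is chemoselective removal of a phenolic acetate from the O,O-diacetate.
- The diacetate is cut at C4–C5 into decanal and the terminal enol acetate of O-acetylzingerone. They are joined by a catalytic enantioselective acetoxy-aldol in which the enol acetyl group ends up on the new C5 oxygen; this sets the only stereocentre (S).
- The enol acetate comes from zingerone and acetic anhydride through the kinetic dianion, so one operation installs both acetyl groups.
- No ring is formed; the only ring, the arene, is bought with zingerone.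

**Assumptions**
- The acid catalyst of step 2 is the (S,S)-imidodiphosphorimidate (IDPi) built from two (S)-3,3'-bis[3,5-bis(trifluoromethyl)phenyl]-1,1'-bi-2-naphthol units, with an N-trifluoromethanesulfonyl group on each phosphorus.
- This enantiomer is taken to expose the Re face of decanal. The sense of induction of a new reaction must be confirmed on the first run; if it is reversed, the (R,R)-acid is used.
- LiN(iPr)2 is used as the commercial solution.

Step 1
Reactants: 1 zingerone [4-(4-hydroxy-3-methoxyphenyl)butan-2-one]
Product: 3 bis-acetate [4-(4-acetoxy-3-methoxyphenyl)but-1-en-2-yl acetate], via dilithium dianion 2 (not isolated)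
Conditions: LiN(iPr)2 (2.2 equiv), THF, −78 °C, 45 min; cannulated into Ac2O (5 equiv), THF, −78 → 0 °C; aq. NaHCO3
Reagents that add atoms: acetic anhydride, CC(=O)OC(C)=O
Why: The hindered amide base removes the phenol proton and then, under kinetic control, a proton of the methyl group, and inverse addition into excess anhydride traps both oxygens by O-acylation (kinetic enolate trapping as the enol acetate), so the future C5 acetate and the phenol protection are installed together; no stereocentre is formed.

Step 2
Reactants: 3 bis-acetate [4-(4-acetoxy-3-methoxyphenyl)but-1-en-2-yl acetate]; 4 decanal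
Product: 6 diacetate [(5S)-1-(4-acetoxy-3-methoxyphenyl)-3-oxotetradecan-5-yl acetate], via oxocarbenium adduct 5 (not isolated)
Conditions: (S,S)-IDPi acid (3 mol%), 4 (1.5 equiv, added over 6 h), toluene, −40 °C, 48 h; then Et3N
Reagents that add atoms: none
Why: Proposed new method: an enantioselective acetoxy-aldol (acyl-transfer Mukaiyama-type aldol, or "acyl-ene" reaction) in which the confined strong acid protonates decanal inside its chiral pocket, the terminal carbon of the 1,1-disubstituted enol acetate (a π-nucleophile comparable to the simple alkenes and dienes that such acids already engage with aliphatic aldehydes) attacks the exposed Re face to give oxocarbenium 5 ion-paired with the chiral anion, and the new hydroxyl takes over the acetyl group through a six-membered transition state, which makes the addition irreversible, releases the ketone, returns the proton to the catalyst and leaves the arene oxygen untouched; Re-face attack gives S at C5 because CH2C(=O) outranks nonyl, and the closest known reaction types are the IDPi-catalysed Mukaiyama aldol, Hosomi–Sakurai, carbonyl-ene and Prins reactions of aliphatic aldehydes and the racemic Lewis-acid-promoted addition of enol acetates to aldehydes.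

Step 3
Reactants: 6 diacetate [(5S)-1-(4-acetoxy-3-methoxyphenyl)-3-oxotetradecan-5-yl acetate]
Product: 7 target [(5S)-1-(4-hydroxy-3-methoxyphenyl)-3-oxotetradecan-5-yl acetate]
Conditions: NH4OAc (8 equiv), MeOH/H2O 9:1, 23 °C, 6 h
Reagents that add atoms: none
Why: Chemoselective transesterification: the aryl acetate (phenoxide leaving group) is methanolysed in the near-neutral buffer far faster than the secondary alkyl acetate, and the absence of strong base avoids E1cB loss of acetate from the β-acetoxy ketone, so C5 is untouched.

**Compound list**
1 | zingerone, 4-(4-hydroxy-3-methoxyphenyl)butan-2-one | CC(=O)CCc1ccc(O)c(OC)c1 | starting material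
2 | dilithium dianion of zingerone, dilithium 2-methoxy-4-(3-oxidobut-3-en-1-yl)phenolate | [Li+].[Li+].C=C([O-])CCc1ccc([O-])c(OC)c1 | intermediate
3 | bis-acetate, 4-(4-acetoxy-3-methoxyphenyl)but-1-en-2-yl acetate | C=C(CCc1ccc(OC(C)=O)c(OC)c1)OC(C)=O | intermediate
4 | decanal | CCCCCCCCCC=O | starting material
5 | oxocarbenium adduct, O-acetyl oxocarbenium ion of (5S)-1-(4-acetoxy-3-methoxyphenyl)-5-hydroxytetradecan-3-one, paired with the catalyst anion | CCCCCCCCC[C@H](O)CC(CCc1ccc(OC(C)=O)c(OC)c1)=[O+]C(C)=O | intermediate
6 | diacetate, (5S)-1-(4-acetoxy-3-methoxyphenyl)-3-oxotetradecan-5-yl acetate | CCCCCCCCC[C@@H](CC(=O)CCc1ccc(OC(C)=O)c(OC)c1)OC(C)=O | intermediate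
7 | (5S)-1-(4-hydroxy-3-methoxyphenyl)-3-oxotetradecan-5-yl acetate, the 5-acetate of (S)-[10]-gingerol | CCCCCCCCC[C@@H](CC(=O)CCc1ccc(O)c(OC)c1)OC(C)=O | target

**Step count**
Total steps: 3. Longest linear sequence: 3 steps (1 → 3 → 6 → 7); decanal 4 enters at step 2.

**Steps most likely to fail**

Step 2 (the proposed new acetoxy-aldol). The enol acetate may be too weak a nucleophile, decanal may self-condense or trimerise under the strong acid, or the enantioselectivity may be low. The fallback uses known enamine catalysis and sets out from 1 and 4. Decanal is added slowly at −20 °C to an excess of zingerone (4 equiv, recovered) in CHCl3 containing L-proline (30 mol%) or, for higher selectivity, the known L-prolinamide of (S)-2-amino-4-methyl-1,1-diphenylpentan-1-ol (10 mol%). This direct aldol goes through the methyl-side enamine and Re-face attack on the aldehyde and gives (5S)-5-hydroxy-1-(4-hydroxy-3-methoxyphenyl)tetradecan-3-one F2, which is (S)-[10]-gingerol. Acetylation of both hydroxyl groups (Ac2O, pyridine, 0 → 23 °C) gives 6, where the route is rejoined before step 3.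

Step 1 (kinetic bis-acetylation). Amine-mediated equilibration of the enolate or competing C-acylation may contaminate 3 with the internal enol acetate or a 1,3-diketone. The fallback sets out from 1 and fixes the regiochemistry at a purifiable silyl stage. LiN(iPr)2 (2.2 equiv) and Me3SiCl (2.5 equiv) in THF at −78 °C give trimethyl({4-[3-methoxy-4-(trimethylsilyloxy)phenyl]but-1-en-2-yl}oxy)silane F1, which is distilled free of the internal isomer. CH3Li (2.1 equiv, THF, 0 °C) then regenerates dianion 2 regiospecifically and free of amine, and inverse quench into Ac2O gives 3, where the route is rejoined.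

Step 3 (selective removal of the aryl acetate). The alkyl acetate may be partly cleaved, or acetic acid may be eliminated to the enone ([10]-shogaol). The fallback changes the protecting group and sets out from 1. tBuMe2SiCl and imidazole in DMF give 4-{4-[(tert-butyldimethylsilyl)oxy]-3-methoxyphenyl}butan-2-one F3. LiN(iPr)2 (1.1 equiv, THF, −78 °C) gives lithium 4-{4-[(tert-butyldimethylsilyl)oxy]-3-methoxyphenyl}but-1-en-2-olate F4, and inverse quench into Ac2O gives 4-{4-[(tert-butyldimethylsilyl)oxy]-3-methoxyphenyl}but-1-en-2-yl acetate F5. The acetoxy-aldol of step 2 with 4 gives (5S)-1-{4-[(tert-butyldimethylsilyl)oxy]-3-methoxyphenyl}-3-oxotetradecan-5-yl acetate F6. KHF2 in MeOH at 23 °C, which cleaves phenolic silyl ethers under mildly acidic conditions, returns the route at 7.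

**Further compounds**
F1 | step 1 | trimethyl({4-[3-methoxy-4-(trimethylsilyloxy)phenyl]but-1-en-2-yl}oxy)silane | C=C(CCc1ccc(O[Si](C)(C)C)c(OC)c1)O[Si](C)(C)C
F2 | step 2 | (5S)-5-hydroxy-1-(4-hydroxy-3-methoxyphenyl)tetradecan-3-one | CCCCCCCCC[C@H](O)CC(=O)CCc1ccc(O)c(OC)c1
F3 | step 3 | 4-{4-[(tert-butyldimethylsilyl)oxy]-3-methoxyphenyl}butan-2-one | CC(=O)CCc1ccc(O[Si](C)(C)C(C)(C)C)c(OC)c1
F4 | step 3 | lithium 4-{4-[(tert-butyldimethylsilyl)oxy]-3-methoxyphenyl}but-1-en-2-olate | [Li+].C=C([O-])CCc1ccc(O[Si](C)(C)C(C)(C)C)c(OC)c1
F5 | step 3 | 4-{4-[(tert-butyldimethylsilyl)oxy]-3-methoxyphenyl}but-1-en-2-yl acetate | C=C(CCc1ccc(O[Si](C)(C)C(C)(C)C)c(OC)c1)OC(C)=O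
F6 | step 3 | (5S)-1-{4-[(tert-butyldimethylsilyl)oxy]-3-methoxyphenyl}-3-oxotetradecan-5-yl acetate | CCCCCCCCC[C@@H](CC(=O)CCc1ccc(O[Si](C)(C)C(C)(C)C)c(OC)c1)OC(C)=O
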